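- Divide the rate of right-handed product by that of left-handed product, each per unit of its own substrate, and time drops out: if that ratio holds steady, it equals ln(fraction of right-handed substrate left) / ln(fraction of left-handed substrate left).

the same everywhere: free catalyst 0.5 mol%

| charge | left-handed substrate | right-handed substrate | coupling partner | remark | time |
|---|---|---|---|---|---|
| elm | 0.050 M | 0.050 M | 2 equiv (fed, over 6.0 h) | run made earlier |  |
| maple | 0.075 M | 0.075 M | 2 equiv (fed, over 6.0 h) | run made earlier |  |
| flask | 0.10 M | 0.10 M | 2.00 equiv (fed, over 6.0 h) |  | 6.0 h |

- elm (time / h: left-handed product / %, right-handed product / %): 0.500: 1.5, 0.6; 0.833: 0.2, 2.3; 1.33: 1.5, 1.0; 2.00: 1.8, 2.4; 3.00: 3.6, 3.7; 5.00: 6.5, 9.9; 8.00: 11.6, 20.9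
- maple (time / h: left-handed product / %, right-handed product / %): 0.500: 0, 1.2; 0.833: 0, 0.6; 1.33: 0, 1.8; 2.00: 1.4, 4.2; 3.00: 3.9, 8.1; 5.00: 8.5, 16.4; 8.00: 18.6, 28.4

(readings scatter by 1 percentage point)

- free catalyst is single-handed; left-handed substrate and right-handed substrate are mirror images of each other, charged as a racemate, each of them at the stated concentration
- steps thought possible: coupling partner <-> dormant form; coupling partner -> decomposed reagent; free catalyst + left-handed substrate <-> catalyst intermediate A; left-handed product <-> right-handed product; coupling partner + catalyst intermediate A -> free catalyst + left-handed product; coupling partner + catalyst intermediate B -> free catalyst + right-handed product; free catalyst + right-handed substrate <-> catalyst intermediate B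
- an excess is the difference of the two amounts in percent of their sum
- an excess is below zero if the other one leads

1. excess of left-handed product over right-handed product in the product at 20 min
2. excess of left-handed product over right-handed product in the product at 6.0 h
3. part of the left-handed substrate and right-handed substrate charged together that has reacted at 6.0 h

- Read it from the last maple point: that logarithm ratio, the selectivity factor, is 1.80. Read it from the last elm point too: 2.05, higher, though both readings carry their scatter. Carry the maple value to the flask.
- Scale the conversion: at 8.00 h, maple over elm is 1.45, against a concentration ratio of 1.50. Scaling maple by concentration puts the flask at 16.0% reacted at 3.00 h and, interpolating, 43.0% at 6.0 h.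
- Draw the excess: reckon it at the start as one minus the factor over one plus the factor, −28.7%, my answer for 20 min.
- Approximate the left-handed remainder as the unreacted fraction raised to two over one plus the factor, and the right-handed remainder as that raised to the factor. My reckoning then puts the flask's excess at −26.3% at 3.00 h and −21.8% at 6.0 h.
- The forecast, with its excesses from “Treating the runs as a kinetic resolution”, gives −35% (−55% to −18%) at 20 min, −24% (−33% to −15%) at 6.0 h and 41% (34% to 48%) reacted at 6.0 h, each below my reckoning.
- The flask gives −44.5% at 20 min, −19.1% at 6.0 h and 42.2% reacted, with 67% of its left-handed substrate and 48% of its right-handed substrate left. Put those remainders into the factor: 1.85. Turn the flask's early excess back into a factor: 2.60, higher, so the factor in this flask did not hold steady.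

    coupling partner ⇌ dormant form (K = 0.190, k = 7.86 × 10⁻⁴ min⁻¹)
    coupling partner → decomposed reagent (k = 9.09 × 10⁻⁴ min⁻¹)
    free catalyst + left-handed substrate ⇌ catalyst intermediate A (K = 4.02 M⁻¹, k = 41.5 M⁻¹ min⁻¹)
    left-handed product ⇌ right-handed product (k = 4.93 × 10⁻⁴ min⁻¹)
    coupling partner + catalyst intermediate A → free catalyst + left-handed product (k = 26.9 M⁻¹ min⁻¹)
    coupling partner + catalyst intermediate B → free catalyst + right-handed product (k = 11.6 M⁻¹ min⁻¹)
    free catalyst + right-handed substrate ⇌ catalyst intermediate B (K = 26.1 M⁻¹, k = 25.6 M⁻¹ min⁻¹)

- Apply the factor to the neighbour flask with 0.800 equiv of coupling partner, taking its 18.6% reacted: the carried 1.80 gives −25.9%. That neighbour computes to −31.1%, and its remainders, 88% of its left-handed substrate and 75% of its right-handed substrate, give a factor of 2.31.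

Readings and results are simulated on assumed constants; the scatter is artificial.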